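Amounts first: two earlier runs each charged 1 mM of starting material in 2 equal portions, 1.0 min apart, with different amounts of enzyme. Alder takes its starting material the same way, while cedar gets its whole charge at the start.

| setting | north-east | south | alder | cedar |
|---|---|---|---|---|
| starting material | 1 mM (in portions, 2) | 1 mM (in portions, 2) | 1.0 mM (in portions, 2) | 1.0 mM |
| enzyme | 0.14 µM | 0.32 µM | 0.21 µM | 0.10 µM |
| remark | run made earlier; portions every 1.0 min | run made earlier; portions every 1.0 min | the portions of starting material follow each other after 1.0 min, the first at the start | everything together at the start |
| time |  |  | 2.5 min | 2.5 min |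

| run | time / min | product / % |
|---|---|---|
| north-east | 0.333 | 12.0 |
| north-east | 0.667 | 20.0 |
| north-east | 1.00 | 28.1 |
| north-east | 1.33 | 41.0 |
| north-east | 2.00 | 59.5 |
| north-east | 2.50 | 69.2 |
| south | 0.167 | 13.1 |
| south | 0.417 | 26.6 |
| south | 0.667 | 35.0 |
| south | 1.00 | 41.4 |
| south | 1.50 | 69.6 |
| south | 2.00 | 83.2 |
| south | 2.50 | 91.3 |

(readings scatter by 0.5 percentage points)

* which one finishes higher in amount of product, in percent of the starting material charged ("neither" within 2 percentage points) (alder / cedar / neither)
* amount of product at the end, in percent of the starting material charged, alder
* amount of product at the end, in percent of the starting material charged, cedar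



Write S for the starting material left, as a share of the charge, and E for the enzyme concentration. Within a stretch, the fall of ln S per minute is a pseudo-first-order constant, and dividing it by E lets runs with different enzyme be compared. After the second portion, north-east reads 3.97 /µM/min and south reads 3.91 /µM/min. Their mean is κ = 3.94 /µM/min, the constant per enzyme with the whole charge in. The first minute, with half the charge in, reads 5.90 /µM/min and 5.50 /µM/min, so their mean κ₀ = 5.70 /µM/min is higher than κ.

Two chemists dispute cedar. Ana says the constant follows the amount charged, so cedar runs at κ from the start and reaches 62.6 %. Ben says each later portion costs activity, so cedar, which gets none, keeps κ₀ and reaches 75.9 %. Both put alder first: with κ₀ for the first minute and κ afterwards, alder reaches 81.2 %, higher than either cedar number.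

The forecast holds that "the activity steps down with the amount charged" and names alder. It gives alder 82 % (79 % to 85 %) and cedar 66 % (61 % to 77 %), which leans to Ana without being her number.

Alder ends at 81.7 % and cedar at 66.6 %, and cedar stands further from Ben's number than from Ana's. Ben's κ₀ keeps its region: the first minute of north-east and south, with half the charge in.

    starting material + enzyme → product + enzyme, rate k1*[starting material]*[enzyme]/(1 + ([starting material]/Km1) + ([product]/Kp1)) (1.90 mM, 0.860 mM, k = 1.30 × 10⁵ /M/s)

Cedar's starting material fell from 50 % at 1.5 min to 33 % at 2.50 min, and that stretch reads 4.10 /µM/min, beside κ of 3.94 /µM/min. For a further flask, like cedar but with 0.0400 µM of enzyme, κ reckons 32.6 % product, and that flask gave 37.6 %.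

All runs come from a simulation for an exercise; the scatter is artificial.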